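## The problem

The target is a biflavonoid ether. A (2S)-flavanone carries a chelated hydroxyl at C5, a methoxy group at C7 and, at C6, an aryloxy group that is ring B (the C4' oxygen) of apigenin. Ring A of the flavanone is oxygenated at four neighbouring carbons (C5, C6, C7 and C8a) with only C8 free, and the diaryl ether oxygen sits between two oxygenated carbons. C2 is the only stereocentre, so no other centre can relay to it; it must come from a reagent or catalyst. C2 is also fragile: it is a benzylic ether carbon β to the C4 ketone, lost under base by retro-oxa-Michael opening to the chalcone and under strong acid by ionisation of C2–O1. Four phenols must be freed at the end without base, and of the two ring A oxygens O5 must end free while O7 stays methylated. The enabling feature is that, with O5 and O7 both methylated and ring C still open, the 3,5-dimethoxy-4-aryloxyphenyl ether has a mirror plane through O1, C8a, C6 and the diaryl ether oxygen. The future C4a and C8 are then equivalent, each ortho to O1, ortho to one methoxy group and para to the other. Once C4=O exists, chelation singles out the O5 methyl group.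

## Retrosynthesis

**Unmasking (19 from 18 from 17).** The last bond cut is O5–CH3 of dimethyl ether 18, using a boron Lewis acid held by C4=O; before that, the three benzylic C–O bonds of 17 (two ethers, one carbonate) are cut by hydrogenolysis. Hydrogenolysis is placed first because BCl3 also cleaves aryl benzyl ethers, fastest the one peri to the flavone carbonyl, and would release benzyl cations beside three electron-rich rings. With the benzyl groups gone, the chelated methyl ether is the only Lewis-acid-labile group in 18. The forward steps must leave the flavone C2=C3 bond, the aryl ketone and the benzylic C2–O1 bond alone and must not epimerise C2.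

**Ring C (17 from 16).** The C4–C4a bond is cut, giving acid 16, in which C2 is already an (S)-configured benzylic aryl ether. Cutting O1–C8a instead would need a halogen at C8a and a desymmetrised ring A. Cutting O1–C2 (oxa-Michael closure of a 2'-hydroxychalcone) would leave the stereocentre to a reversible, poorly controlled cyclisation under base. In 16 ring A is symmetric, so the acylation has no regiochemical choice. The forward reaction must acylate faster than the C2–O1 bond ionises. For that reason ring B carries a benzyl carbonate and not an ether: the carbonate oxygen is a much weaker donor.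

**The C2–O1 ether (16 from 15, from 9 and 14).** The tert-butyl ester 15 is the precursor of 16. It is cleaved by acid because hydroxide would expel the phenoxide by E1cB and destroy the carbonate. Cutting C2–O1 of 15 gives phenol 9 and (R)-carbinol 14, joined by Mitsunobu inversion. Conjugate addition of 9 to a cinnamate would form the same bond but has no dependable enantiocontrol. The two fragments are of similar size, so the route is convergent. The forward step must be a clean SN2 reaction; the carbonate disfavours the SN1 path, and 14, the cheaper partner, can be used in excess.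

**The carbinol (14 from 13, from 11 and 12, from 10).** The C2–H bond of 14 comes from catalyst-controlled transfer hydrogenation of β-keto ester 13. The C3–C4 unit of the flavanone comes from diazo ester 12, inserted into the formyl C–H bond of carbonate 11, which is made from 4-hydroxybenzaldehyde 10. The carbonate is installed first because it makes the aldehyde more electrophilic and suppresses aryl migration in the homologation.

**The ring A phenol (9 from 7).** The C–OH bond of 9 is traced to the C–Br bond of 7 (borylation, then oxidation through boronate 8). A bromine atom is the protecting group: it is inert to the SNAr, aldol and oxidation steps, needs no selective installation, and fixes the position of the future O1.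

**The flavone (7 from 6, from 2 and 5).** The pyranone O1–C2 bond and the C2=C3 unsaturation of 7 come from oxidative cyclisation of 2'-hydroxychalcone 6. The Cα=Cβ bond of 6 comes from Claisen–Schmidt condensation of acetophenone 2 with aldehyde 5. The forward steps are standard; the benzyl ethers, the aryl bromide and the diaryl ether must survive hydroxide and hot DMSO.

**Diaryl ether and acetophenone (5 from 3 and 4; 2 from 1).** The hindered diaryl ether C–O bond is cut to phenol 3 and 4-fluorobenzaldehyde 4. SNAr is preferred to a copper coupling because the para-formyl group activates the fluoride and later serves as the chalcone carbonyl partner. Acetophenone 2 is the bis(benzyl) ether of 1; the chelated ortho hydroxyl is left free.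

## Roads not taken

**Alternative 1:** Here the pyranone ring of the second unit would be closed at the chromone oxidation level, without ring B, by cutting C2=C3 of chromone A1. The forward key step heats the phenacylidene triphenylphosphorane A2, whose ortho oxygen is formylated, in toluene. The ylide carbon adds to the formate carbonyl and Ph3PO is lost. C2 and its aryl group would then have to be put on A1, most plausibly by an enantioselective conjugate arylation with an arylboronic acid.
- Merits: the closure is neutral and thermal; no stereocentre is exposed to it; O5 is a benzyl ether from the start, so a single hydrogenolysis ends the synthesis with no Lewis acid demethylation; the stereocentre would be set catalytically at a late, convergent stage. In these respects the road is better than the chosen one.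
- Weak points: ring A of A2 is unsymmetrical and pentasubstituted (acyl, formyloxy, methoxy, aryloxy, benzyloxy), and every group has to be placed by hand. The ylide requires α-halogenation of a very electron-rich acetophenone. The aryl formate is an acylating agent and is labile. The conjugate arylation would have to work on a chromone with a peri alkoxy group while a second enone, the flavone, is present.
- Comparison: the chosen plan sets against this a ring A that needs no regiocontrol, a shorter path to it, and a closure of established type with the stereocentre already in place.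

**Alternative 2:** This road cuts C4–C4a of the apigenin unit and not of the flavanone. The (Z)-β-aryloxycinnamic acid A4 is activated with trifluoroacetic anhydride and acylates its 3,5-bis(benzyloxy)phenoxy ring to give flavone A3, which is the same compound as phenol 9.
- Merits: it is the same reaction type as the chosen key step, the phloroglucinol ring is again symmetric, and the hydroxide aldol and hot DMSO oxidation are avoided. For the preparation of 9 it is about equal in length.
- Weak points: A4 arises from addition of a phenol to an arylpropiolate, which gives E/Z mixtures, and only the Z acid can close. The free phenol of A4 would be trifluoroacetylated, and its ring is as electron-rich as the ring meant to be acylated, so it needs a protecting group. Above all, the step builds the achiral half; ring C and C2 of the flavanone still have to be made as in the chosen plan.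
- Comparison: it is a variant for one fragment and not a competitor. The chosen route sets against it a chalcone sequence that gives a single isomer, with a bromine atom in place of a phenol protecting group.

**Alternative 3:** This road cuts O1–C8a. The anti diol A6, which has a bromine atom at the future C8a, is closed with CuI, 1,10-phenanthroline and Cs2CO3 to the (2S,4S)-flavan-4-ol A5. The diol would come from asymmetric hydrogenation of a 1,3-diketone.
- Merits: C2 is set by hydrogenation and retained through the closure; there is no inversion step and no acid near the benzylic ether. Without a C4 carbonyl there is no retro-oxa-Michael path under the basic coupling. Only the C2 hydroxyl can reach C8a. Ring B can carry a plain benzyl ether. In stereochemical security this road is better than the chosen one, whose open question is the acid lability of the benzylic ether.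
- Weak points: ring A of A6 loses its symmetry and becomes pentasubstituted with a bromine that must be placed regioselectively. The diketone contains a di-ortho-substituted aryl ketone, which is a poor hydrogenation substrate. The coupling needs hot carbonate base next to a flavone and two benzylic alcohols. A5 still has to be oxidised at C4 and demethylated at O5.
- Comparison: the chosen plan sets against this a halogen-free symmetric ring A, no reduction–oxidation detour and fewer steps.

Key step: step 11

Assumption: compounds 1, 3, 4, 10 and 12 are taken as commercial; the catalyst enantiomer in step 8 is the one expected to give the (R)-carbinol and would be checked against racemic material.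

## Route

Step 1
Reactants: 1 2',4',6'-trihydroxyacetophenone
Product: 2 1-[2,4-bis(benzyloxy)-6-hydroxyphenyl]ethan-1-one
Conditions: BnBr (2.1 equiv), K2CO3 (2.2 equiv), DMF, 0 °C to rt
Reagents that add atoms: benzyl bromide, BrCc1ccccc1
Why: Williamson O-benzylation; one ortho hydroxyl stays hydrogen-bonded to the acetyl carbonyl and is far less nucleophilic, so alkylation should stop at the bis(benzyl) ether and leave the chelated phenol for the chalcone and flavone steps.

Step 2
Reactants: 3 4-bromo-2,6-dimethoxyphenol; 4 4-fluorobenzaldehyde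
Product: 5 4-(4-bromo-2,6-dimethoxyphenoxy)benzaldehyde
Conditions: K2CO3, DMF, 120 °C
Reagents that add atoms: none
Why: SNAr (addition–elimination) of the hindered phenoxide on the para-formyl-activated aryl fluoride; the bromide sits on the electron-rich ring, is not activated and should be retained.

Step 3
Reactants: 2 1-[2,4-bis(benzyloxy)-6-hydroxyphenyl]ethan-1-one; 5 4-(4-bromo-2,6-dimethoxyphenoxy)benzaldehyde
Product: 6 (E)-1-[2,4-bis(benzyloxy)-6-hydroxyphenyl]-3-[4-(4-bromo-2,6-dimethoxyphenoxy)phenyl]prop-2-en-1-one
Conditions: KOH (50% aq), EtOH/THF, rt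
Reagents that add atoms: none
Why: Claisen–Schmidt condensation; 5 has no α-hydrogen, the methyl ketone enolate adds and E1cB dehydration gives the (E)-chalcone, while benzyl ethers, aryl bromide and diaryl ether are stable to hydroxide at rt.

Step 4
Reactants: 6 (E)-1-[2,4-bis(benzyloxy)-6-hydroxyphenyl]-3-[4-(4-bromo-2,6-dimethoxyphenoxy)phenyl]prop-2-en-1-one
Product: 7 5,7-bis(benzyloxy)-2-[4-(4-bromo-2,6-dimethoxyphenoxy)phenyl]-4H-chromen-4-one
Conditions: I2 (10 mol%), DMSO, 130 °C
Reagents that add atoms: none
Why: Iodine-catalysed oxidative cyclisation of a 2'-hydroxychalcone: oxa-Michael closure of the chelated phenol, α-iodination and loss of HI give the flavone, and DMSO reoxidises HI to I2.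

Step 5
Reactants: 7 5,7-bis(benzyloxy)-2-[4-(4-bromo-2,6-dimethoxyphenoxy)phenyl]-4H-chromen-4-one
Product: 9 5,7-bis(benzyloxy)-2-[4-(4-hydroxy-2,6-dimethoxyphenoxy)phenyl]-4H-chromen-4-one, via aryl pinacol boronate 8 (not isolated)
Conditions: B2pin2 (1.2 equiv), PdCl2(dppf) (3 mol%), KOAc (3 equiv), 1,4-dioxane, 90 °C; then NaBO3·4H2O (3 equiv), THF/H2O, rt
Reagents that add atoms: bis(pinacolato)diboron, CC1(C)OB(OC1(C)C)B1OC(C)(C)C(C)(C)O1 (its atoms appear only in intermediate 8); sodium perborate tetrahydrate, [Na+].[Na+].O[B-]1(O)OO[B-](O)(O)OO1 (source of the phenol oxygen)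
Why: Miyaura borylation of the unhindered aryl bromide, then oxidation of the aryl boronate by 1,2-aryl shift from boron to oxygen, places the hydroxyl para to the diaryl ether oxygen with no regiochemical choice; perborate is mild enough to leave the flavone enone alone.

Step 6
Reactants: 10 4-hydroxybenzaldehyde
Product: 11 benzyl 4-formylphenyl carbonate
Conditions: CbzCl (1.1 equiv), Et3N, CH2Cl2, 0 °C
Reagents that add atoms: benzyl chloroformate, O=C(Cl)OCc1ccccc1
Why: O-acylation of the phenol by the chloroformate; the carbonate weakens the donor strength of the ring B oxygen for steps 7 to 11 and is removable later by hydrogenolysis without base.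

Step 7
Reactants: 11 benzyl 4-formylphenyl carbonate; 12 tert-butyl diazoacetate
Product: 13 tert-butyl 3-{4-[(benzyloxycarbonyl)oxy]phenyl}-3-oxopropanoate
Conditions: SnCl2 (10 mol%), CH2Cl2, rt
Reagents that add atoms: none
Why: Roskamp homologation: Lewis-acid-assisted addition of the diazo ester to the aldehyde, then 1,2-hydride shift with loss of N2, gives the β-keto ester; the electron-poor aryl group disfavours the competing aryl shift.

Step 8
Reactants: 13 tert-butyl 3-{4-[(benzyloxycarbonyl)oxy]phenyl}-3-oxopropanoate
Product: 14 tert-butyl (3R)-3-{4-[(benzyloxycarbonyl)oxy]phenyl}-3-hydroxypropanoate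
Conditions: RuCl[(R,R)-TsDPEN](p-cymene) (1 mol%), HCO2H/Et3N (5:2), EtOAc, 30 °C
Reagents that add atoms: none
Why: Noyori–Ikariya asymmetric transfer hydrogenation of an aryl ketone; the (R,R) catalyst should deliver hydride to the face that gives the (R)-carbinol, in the same sense as for acetophenone, and the buffered, non-alcoholic medium spares the aryl carbonate and the tert-butyl ester.

Step 9
Reactants: 9 5,7-bis(benzyloxy)-2-[4-(4-hydroxy-2,6-dimethoxyphenoxy)phenyl]-4H-chromen-4-one; 14 tert-butyl (3R)-3-{4-[(benzyloxycarbonyl)oxy]phenyl}-3-hydroxypropanoate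
Product: 15 tert-butyl (3S)-3-{4-[(benzyloxycarbonyl)oxy]phenyl}-3-(4-{4-[5,7-bis(benzyloxy)-4-oxo-4H-chromen-2-yl]phenoxy}-3,5-dimethoxyphenoxy)propanoate
Conditions: PPh3, DIAD, toluene/THF, 0 °C to rt (14 in excess)
Reagents that add atoms: none
Why: Mitsunobu etherification; the phenoxide of 9 displaces the oxyphosphonium group of 14 by SN2 with inversion, turning the (R)-carbinol into the (S)-aryl ether, and the carbonate on the aryl group disfavours an SN1 path.

Step 10
Reactants: 15 tert-butyl (3S)-3-{4-[(benzyloxycarbonyl)oxy]phenyl}-3-(4-{4-[5,7-bis(benzyloxy)-4-oxo-4H-chromen-2-yl]phenoxy}-3,5-dimethoxyphenoxy)propanoate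
Product: 16 (3S)-3-{4-[(benzyloxycarbonyl)oxy]phenyl}-3-(4-{4-[5,7-bis(benzyloxy)-4-oxo-4H-chromen-2-yl]phenoxy}-3,5-dimethoxyphenoxy)propanoic acid
Conditions: TFA/CH2Cl2 (1:4), 0 °C to rt
Reagents that add atoms: none
Why: Acidolysis of the tert-butyl ester with loss of isobutene; acid is used because hydroxide would expel the phenoxide by E1cB and cleave the carbonate, whereas benzyl ethers and the carbonate should tolerate brief exposure to TFA.

Step 11
Reactants: 16 (3S)-3-{4-[(benzyloxycarbonyl)oxy]phenyl}-3-(4-{4-[5,7-bis(benzyloxy)-4-oxo-4H-chromen-2-yl]phenoxy}-3,5-dimethoxyphenoxy)propanoic acid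
Product: 17 benzyl 4-[(2S)-6-{4-[5,7-bis(benzyloxy)-4-oxo-4H-chromen-2-yl]phenoxy}-5,7-dimethoxy-4-oxo-3,4-dihydro-2H-chromen-2-yl]phenyl carbonate
Conditions: (CF3CO)2O (3 equiv), CH2Cl2, 0 °C to rt
Reagents that add atoms: none
Why: Trifluoroacetic anhydride converts the acid into the mixed anhydride, whose acyl carbon (as such or as the acylium ion pair it ionises to) is attacked by the ring A carbon ortho to O1; loss of the proton from the σ-complex gives the aryl ketone and closes ring C. The closest known reaction type is the anhydride-mediated Friedel–Crafts cyclisation of 3-aryloxypropanoic and 3-aryl-3-aryloxypropanoic acids to chroman-4-ones and flavanones. Ring C forms by 6-exo-trig attack on the anhydride carbonyl (6-exo-dig if the free acylium ion is the electrophile), with the C=O bond outside the new ring. No stereocentre is created, and C2 is carried through unchanged because none of its bonds takes part. Regioselectivity is not required: the two carbons ortho to O1 are exchanged by the mirror plane of the 3,5-dimethoxy-4-aryloxyphenyl ether, and each is activated by O1, an ortho methoxy and a para methoxy group, whereas the flavone ring A is deactivated by its carbonyl and ring B by the carbonate. The selectivity that is required is acylation over ionisation of the C2–O1 bond, which would racemise C2 or eliminate to the cinnamic acid; the carbonate keeps the benzylic carbon about as electron-poor as in the unsubstituted phenyl case, the β-carbonyl destabilises the cation, and no strong acid is added. Once the ketone has formed, O1 is conjugated with it and less basic, which protects the product.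

Step 12
Reactants: 17 benzyl 4-[(2S)-6-{4-[5,7-bis(benzyloxy)-4-oxo-4H-chromen-2-yl]phenoxy}-5,7-dimethoxy-4-oxo-3,4-dihydro-2H-chromen-2-yl]phenyl carbonate
Product: 18 (2S)-6-[4-(5,7-dihydroxy-4-oxo-4H-chromen-2-yl)phenoxy]-2-(4-hydroxyphenyl)-5,7-dimethoxy-2,3-dihydro-4H-chromen-4-one
Conditions: H2 (1 atm), 10% Pd/C, EtOAc/THF, rt
Reagents that add atoms: none
Why: Hydrogenolysis of the two aryl benzyl ethers and of the benzyl carbonate (which then loses CO2) in one neutral operation; at 1 atm and with the reaction stopped at full conversion, the flavone C2=C3 bond, the aryl ketone and the benzylic C2–O1 bond should not be reduced.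

Step 13
Reactants: 18 (2S)-6-[4-(5,7-dihydroxy-4-oxo-4H-chromen-2-yl)phenoxy]-2-(4-hydroxyphenyl)-5,7-dimethoxy-2,3-dihydro-4H-chromen-4-one
Product: 19 (2S)-6-[4-(5,7-dihydroxy-4-oxo-4H-chromen-2-yl)phenoxy]-5-hydroxy-2-(4-hydroxyphenyl)-7-methoxy-2,3-dihydro-4H-chromen-4-one
Conditions: BCl3 (1 M in CH2Cl2, excess), CH2Cl2, −78 to 0 °C; then MeOH/H2O
Reagents that add atoms: none
Why: Chelation-controlled demethylation: boron bound to C4=O activates only the peri O5 methyl ether for SN2 attack by chloride, while the unchelated O7 methyl ether and the diaryl ether should not react at this temperature; the phenols are held as borates, which keeps ring B electron-poor and C2 intact, and are released on aqueous work-up.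

## Compound list

1 | 2',4',6'-trihydroxyacetophenone | CC(=O)c1c(O)cc(O)cc1O | starting material
2 | 1-[2,4-bis(benzyloxy)-6-hydroxyphenyl]ethan-1-one | CC(=O)c1c(O)cc(OCc2ccccc2)cc1OCc1ccccc1 | intermediate
3 | 4-bromo-2,6-dimethoxyphenol | COc1cc(Br)cc(OC)c1O | starting material
4 | 4-fluorobenzaldehyde | O=Cc1ccc(F)cc1 | starting material
5 | 4-(4-bromo-2,6-dimethoxyphenoxy)benzaldehyde | COc1cc(Br)cc(OC)c1Oc1ccc(C=O)cc1 | intermediate
6 | (E)-1-[2,4-bis(benzyloxy)-6-hydroxyphenyl]-3-[4-(4-bromo-2,6-dimethoxyphenoxy)phenyl]prop-2-en-1-one | O=C(/C=C/c1ccc(Oc2c(OC)cc(Br)cc2OC)cc1)c1c(O)cc(OCc2ccccc2)cc1OCc1ccccc1 | intermediate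
7 | 5,7-bis(benzyloxy)-2-[4-(4-bromo-2,6-dimethoxyphenoxy)phenyl]-4H-chromen-4-one | COc1cc(Br)cc(OC)c1Oc1ccc(-c2cc(=O)c3c(OCc4ccccc4)cc(OCc4ccccc4)cc3o2)cc1 | intermediate
8 | 5,7-bis(benzyloxy)-2-{4-[2,6-dimethoxy-4-(4,4,5,5-tetramethyl-1,3,2-dioxaborolan-2-yl)phenoxy]phenyl}-4H-chromen-4-one | COc1cc(B2OC(C)(C)C(C)(C)O2)cc(OC)c1Oc1ccc(-c2cc(=O)c3c(OCc4ccccc4)cc(OCc4ccccc4)cc3o2)cc1 | intermediate
9 | 5,7-bis(benzyloxy)-2-[4-(4-hydroxy-2,6-dimethoxyphenoxy)phenyl]-4H-chromen-4-one | COc1cc(O)cc(OC)c1Oc1ccc(-c2cc(=O)c3c(OCc4ccccc4)cc(OCc4ccccc4)cc3o2)cc1 | intermediate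
10 | 4-hydroxybenzaldehyde | O=Cc1ccc(O)cc1 | starting material
11 | benzyl 4-formylphenyl carbonate | O=Cc1ccc(OC(=O)OCc2ccccc2)cc1 | intermediate
12 | tert-butyl diazoacetate | CC(C)(C)OC(=O)C=[N+]=[N-] | starting material
13 | tert-butyl 3-{4-[(benzyloxycarbonyl)oxy]phenyl}-3-oxopropanoate | CC(C)(C)OC(=O)CC(=O)c1ccc(OC(=O)OCc2ccccc2)cc1 | intermediate
14 | tert-butyl (3R)-3-{4-[(benzyloxycarbonyl)oxy]phenyl}-3-hydroxypropanoate | CC(C)(C)OC(=O)C[C@@H](O)c1ccc(OC(=O)OCc2ccccc2)cc1 | intermediate
15 | tert-butyl (3S)-3-{4-[(benzyloxycarbonyl)oxy]phenyl}-3-(4-{4-[5,7-bis(benzyloxy)-4-oxo-4H-chromen-2-yl]phenoxy}-3,5-dimethoxyphenoxy)propanoate | CC(C)(C)OC(=O)C[C@@H](c1ccc(OC(=O)OCc2ccccc2)cc1)Oc1cc(OC)c(Oc2ccc(-c3cc(=O)c4c(OCc5ccccc5)cc(OCc5ccccc5)cc4o3)cc2)c(OC)c1 | intermediate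
16 | (3S)-3-{4-[(benzyloxycarbonyl)oxy]phenyl}-3-(4-{4-[5,7-bis(benzyloxy)-4-oxo-4H-chromen-2-yl]phenoxy}-3,5-dimethoxyphenoxy)propanoic acid | OC(=O)C[C@@H](c1ccc(OC(=O)OCc2ccccc2)cc1)Oc1cc(OC)c(Oc2ccc(-c3cc(=O)c4c(OCc5ccccc5)cc(OCc5ccccc5)cc4o3)cc2)c(OC)c1 | intermediate
17 | benzyl 4-[(2S)-6-{4-[5,7-bis(benzyloxy)-4-oxo-4H-chromen-2-yl]phenoxy}-5,7-dimethoxy-4-oxo-3,4-dihydro-2H-chromen-2-yl]phenyl carbonate | COc1cc2c(c(OC)c1Oc1ccc(-c3cc(=O)c4c(OCc5ccccc5)cc(OCc5ccccc5)cc4o3)cc1)C(=O)C[C@@H](c1ccc(OC(=O)OCc3ccccc3)cc1)O2 | intermediate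
18 | (2S)-6-[4-(5,7-dihydroxy-4-oxo-4H-chromen-2-yl)phenoxy]-2-(4-hydroxyphenyl)-5,7-dimethoxy-2,3-dihydro-4H-chromen-4-one | COc1cc2c(c(OC)c1Oc1ccc(-c3cc(=O)c4c(O)cc(O)cc4o3)cc1)C(=O)C[C@@H](c1ccc(O)cc1)O2 | intermediate
19 | (2S)-6-[4-(5,7-dihydroxy-4-oxo-4H-chromen-2-yl)phenoxy]-5-hydroxy-2-(4-hydroxyphenyl)-7-methoxy-2,3-dihydro-4H-chromen-4-one | COc1cc2c(c(O)c1Oc1ccc(-c3cc(=O)c4c(O)cc(O)cc4o3)cc1)C(=O)C[C@@H](c1ccc(O)cc1)O2 | target

## Step count and risks

Total: 13 steps. Longest linear sequence: 9 steps (steps 1, 3, 4, 5, 9, 10, 11, 12, 13 from 1; equally steps 2, 3, 4, 5, 9 to 13 from 3).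

**Step 11 (key step).** The likeliest failure is ionisation of the benzylic C2–O1 bond in the acidic medium (trifluoroacetic acid is formed as the reaction proceeds). This would erode the enantiomeric purity or lead to elimination to the cinnamic acid with release of phenol 9. Loss of the benzyl ether peri to the flavone carbonyl is a second concern. The fallback keeps the same C4–C4a Friedel–Crafts closure on the symmetric ring A but performs it before any stereocentre exists, and it bypasses steps 9 and 10. It sets out from 9: the phenoxide opens β-propiolactone (KOtBu, THF) to give 3-(4-{4-[5,7-bis(benzyloxy)-4-oxo-4H-chromen-2-yl]phenoxy}-3,5-dimethoxyphenoxy)propanoic acid F1. Trifluoroacetic anhydride closes this to the 5,7-dimethoxychroman-4-one F2. Aerobic dehydrogenation with Pd(OCOCF3)2 in DMSO under O2 gives the 5,7-dimethoxychromone F3. Enantioselective conjugate addition of 4-(benzyloxy)phenylboronic acid, with Pd(OCOCF3)2 and the tert-butyl pyridine–oxazoline ligand enantiomer chosen for the (2S) product, gives the (2S)-2-[4-(benzyloxy)phenyl]flavanone F4. Hydrogenolysis (H2, Pd/C) of its three benzyl ethers returns to the route at 18.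

**Step 9.** The likeliest failure is β-elimination of the activated carbinol to the tert-butyl cinnamate, because the ester acidifies the neighbouring hydrogens; partial loss of stereochemical fidelity through an ion-pair path is the second risk. The fallback uses a carbinol without an acidifying carbonyl and creates the carboxyl group afterwards. It sets out from 11: Keck allylation (allyltributylstannane, Ti(OiPr)4 with the BINOL enantiomer that gives the (R)-carbinol) gives benzyl 4-[(1R)-1-hydroxybut-3-en-1-yl]phenyl carbonate F5. Mitsunobu reaction with 9 gives the (S)-homoallyl aryl ether F6. Cleavage of the alkene with OsO4 (catalytic) and NaIO4 gives the (S)-β-aryloxy aldehyde F7, which is used crude. Pinnick oxidation (NaClO2, NaH2PO4, 2-methyl-2-butene) returns to the route at 16.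

**Step 13.** Demethylation may stall because the borates of the polyphenol precipitate from CH2Cl2, and prolonged Lewis acid contact with an unprotected ring B could cause partial epimerisation at C2 by ring opening. The fallback inverts the order of the last two operations. It sets out from 17: BCl3 with pentamethylbenzene as cation scavenger (CH2Cl2, −78 to 0 °C) should cleave the chelated O5 methyl ether and both benzyl ethers while the molecule is still soluble and ring B still carries its carbonate. This gives benzyl 4-[(2S)-6-[4-(5,7-dihydroxy-4-oxo-4H-chromen-2-yl)phenoxy]-5-hydroxy-7-methoxy-4-oxo-3,4-dihydro-2H-chromen-2-yl]phenyl carbonate F8. Hydrogenolysis of the carbonate (H2, Pd/C) then gives 19; if BCl3 also removes the carbonate, 19 is reached directly.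

**Step 7.** Aromatic aldehydes are the less reactive substrates of the Roskamp homologation, so slow conversion and some aryl migration to the 2-aryl-3-oxo ester may occur. The fallback replaces the insertion by addition and oxidation. It sets out from 11: Reformatsky reaction with tert-butyl bromoacetate and Zn in THF gives racemic tert-butyl 3-{4-[(benzyloxycarbonyl)oxy]phenyl}-3-hydroxypropanoate F9. Dess–Martin oxidation returns to the route at 13.

## Further compounds

F1 | step 11 | 3-(4-{4-[5,7-bis(benzyloxy)-4-oxo-4H-chromen-2-yl]phenoxy}-3,5-dimethoxyphenoxy)propanoic acid | OC(=O)CCOc1cc(OC)c(Oc2ccc(-c3cc(=O)c4c(OCc5ccccc5)cc(OCc5ccccc5)cc4o3)cc2)c(OC)c1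
F2 | step 11 | 6-{4-[5,7-bis(benzyloxy)-4-oxo-4H-chromen-2-yl]phenoxy}-5,7-dimethoxy-2,3-dihydro-4H-chromen-4-one | COc1cc2c(c(OC)c1Oc1ccc(-c3cc(=O)c4c(OCc5ccccc5)cc(OCc5ccccc5)cc4o3)cc1)C(=O)CCO2
F3 | step 11 | 6-{4-[5,7-bis(benzyloxy)-4-oxo-4H-chromen-2-yl]phenoxy}-5,7-dimethoxy-4H-chromen-4-one | COc1cc2occc(=O)c2c(OC)c1Oc1ccc(-c3cc(=O)c4c(OCc5ccccc5)cc(OCc5ccccc5)cc4o3)cc1
F4 | step 11 | (2S)-2-[4-(benzyloxy)phenyl]-6-{4-[5,7-bis(benzyloxy)-4-oxo-4H-chromen-2-yl]phenoxy}-5,7-dimethoxy-2,3-dihydro-4H-chromen-4-one | COc1cc2c(c(OC)c1Oc1ccc(-c3cc(=O)c4c(OCc5ccccc5)cc(OCc5ccccc5)cc4o3)cc1)C(=O)C[C@@H](c1ccc(OCc3ccccc3)cc1)O2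
F5 | step 9 | benzyl 4-[(1R)-1-hydroxybut-3-en-1-yl]phenyl carbonate | C=CC[C@@H](O)c1ccc(OC(=O)OCc2ccccc2)cc1
F6 | step 9 | benzyl 4-[(1S)-1-(4-{4-[5,7-bis(benzyloxy)-4-oxo-4H-chromen-2-yl]phenoxy}-3,5-dimethoxyphenoxy)but-3-en-1-yl]phenyl carbonate | C=CC[C@@H](c1ccc(OC(=O)OCc2ccccc2)cc1)Oc1cc(OC)c(Oc2ccc(-c3cc(=O)c4c(OCc5ccccc5)cc(OCc5ccccc5)cc4o3)cc2)c(OC)c1
F7 | step 9 | benzyl 4-[(1S)-1-(4-{4-[5,7-bis(benzyloxy)-4-oxo-4H-chromen-2-yl]phenoxy}-3,5-dimethoxyphenoxy)-3-oxopropyl]phenyl carbonate | O=CC[C@@H](c1ccc(OC(=O)OCc2ccccc2)cc1)Oc1cc(OC)c(Oc2ccc(-c3cc(=O)c4c(OCc5ccccc5)cc(OCc5ccccc5)cc4o3)cc2)c(OC)c1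
F8 | step 13 | benzyl 4-[(2S)-6-[4-(5,7-dihydroxy-4-oxo-4H-chromen-2-yl)phenoxy]-5-hydroxy-7-methoxy-4-oxo-3,4-dihydro-2H-chromen-2-yl]phenyl carbonate | COc1cc2c(c(O)c1Oc1ccc(-c3cc(=O)c4c(O)cc(O)cc4o3)cc1)C(=O)C[C@@H](c1ccc(OC(=O)OCc3ccccc3)cc1)O2
F9 | step 7 | tert-butyl 3-{4-[(benzyloxycarbonyl)oxy]phenyl}-3-hydroxypropanoate (racemic) | CC(C)(C)OC(=O)CC(O)c1ccc(OC(=O)OCc2ccccc2)cc1
A1 | alternative 1 | 5-(benzyloxy)-6-{4-[5,7-bis(benzyloxy)-4-oxo-4H-chromen-2-yl]phenoxy}-7-methoxy-4H-chromen-4-one | COc1cc2occc(=O)c2c(OCc3ccccc3)c1Oc1ccc(-c3cc(=O)c4c(OCc5ccccc5)cc(OCc5ccccc5)cc4o3)cc1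
A2 | alternative 1 | 3-(benzyloxy)-4-{4-[5,7-bis(benzyloxy)-4-oxo-4H-chromen-2-yl]phenoxy}-5-methoxy-2-[(triphenyl-λ5-phosphanylidene)acetyl]phenyl formate | O=COc1cc(OC)c(Oc2ccc(-c3cc(=O)c4c(OCc5ccccc5)cc(OCc5ccccc5)cc4o3)cc2)c(OCc2ccccc2)c1C(=O)C=P(c1ccccc1)(c1ccccc1)c1ccccc1
A3 | alternative 2 | 5,7-bis(benzyloxy)-2-[4-(4-hydroxy-2,6-dimethoxyphenoxy)phenyl]-4H-chromen-4-one (identical with 9) | COc1cc(O)cc(OC)c1Oc1ccc(-c2cc(=O)c3c(OCc4ccccc4)cc(OCc4ccccc4)cc3o2)cc1
A4 | alternative 2 | (Z)-3-[3,5-bis(benzyloxy)phenoxy]-3-[4-(4-hydroxy-2,6-dimethoxyphenoxy)phenyl]prop-2-enoic acid | OC(=O)/C=C(\Oc1cc(OCc2ccccc2)cc(OCc2ccccc2)c1)c1ccc(Oc2c(OC)cc(O)cc2OC)cc1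
A5 | alternative 3 | 2-(4-{[(2S,4S)-2-[4-(benzyloxy)phenyl]-4-hydroxy-5,7-dimethoxy-3,4-dihydro-2H-chromen-6-yl]oxy}phenyl)-5,7-bis(benzyloxy)-4H-chromen-4-one | COc1cc2c(c(OC)c1Oc1ccc(-c3cc(=O)c4c(OCc5ccccc5)cc(OCc5ccccc5)cc4o3)cc1)[C@@H](O)C[C@@H](c1ccc(OCc3ccccc3)cc1)O2
A6 | alternative 3 | (1S,3S)-3-[4-(benzyloxy)phenyl]-1-(5-{4-[5,7-bis(benzyloxy)-4-oxo-4H-chromen-2-yl]phenoxy}-2-bromo-4,6-dimethoxyphenyl)propane-1,3-diol | COc1cc(Br)c(c(OC)c1Oc1ccc(-c2cc(=O)c3c(OCc4ccccc4)cc(OCc4ccccc4)cc3o2)cc1)[C@@H](O)C[C@@H](c1ccc(OCc2ccccc2)cc1)O
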